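The spring run is the one to start from: the midnight run has the same charge, 0.500 M substrate and 0.600 M coupling partner, and is asked at a later time.

| setting | spring | summer | dusk | midnight |
|---|---|---|---|---|
| substrate | 0.500 M | 0.500 M | 0.750 M | 0.500 M |
| coupling partner | 0.600 M | 1.20 M | 0.600 M | 0.600 M |
| time |  |  |  | 30 min |

- spring run (time / min: [target] / M): 2.1: 0.0145; 4.3: 0.0446; 6.4: 0.0783; 8.6: 0.1108; 11: 0.1435; 13: 0.1717; 15: 0.1985
- summer run (time / min: [target] / M): 2.1: 0.0216; 4.3: 0.0692; 6.4: 0.1109; 8.6: 0.1580; 11: 0.2102; 13: 0.2451; 15: 0.2821
- dusk run (time / min: [target] / M): 2.1: 0.0246; 4.3: 0.0736; 6.4: 0.1244; 8.6: 0.1724; 11: 0.2277; 13: 0.2737; 15: 0.3132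

(readings scatter by 0.002 M)

1. how the opening rate goes with [coupling partner] round the charge of the spring run: the exponent of the rate at two percent of substrate gone to target
2. how the opening rate goes with [substrate] round the charge of the spring run: the exponent of the rate at two percent of substrate gone to target (one fixed amount of target, the same in the runs compared)
3. target in the midnight run at 30 min, as a share of the substrate charged

- Overall: substrate + coupling partner -> target.
- Constant volume, constant temperature.
- Bound and free are read together.
- "The second partner" is coupling partner.
- An order is taken over about fifteen percent of the charge, up and down.

Follow one substrate molecule still present in the spring run and ask for its chance of turning to target within a minute. Over a window of time, this is the natural log of the share of substrate not yet in target at the start over that share at the end, divided by the minutes, read from the readings. From 4.3 min to 8.6 min it reads 0.0365 min⁻¹. From 8.6 min to 15 min it reads 0.0399 min⁻¹, and this later value is the chance per minute. That looks contradictory: the chance reads higher in the later window, yet the share of the coupling partner charge not yet in target in the spring run fell from 92.6 % to 66.9 %.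

The summer run clears this up. Over the later window it made 1.42 times the target of the spring run on 2.00 times the partner, an exponent of 0.501. With that exponent, the fall in the partner share of the spring run scales the chance down by a factor of 0.850, so the higher later reading points to something growing in the spring run, and target, from 0.0446 M to 0.1985 M, is the species read that grows.

My own reckoning holds the chance steady from the spring reading at 15 min, where 60.3 % of the substrate is not yet in target, and, the midnight run having the same charge, gives 66.9 % turned in the midnight run at 30 min. The forecast, reckoned differently, gives 68 %, with orders of 0.6 in coupling partner and 1.1 in substrate, and it “took the orders as lag-corrected”.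

The midnight run gives 68.6 %, and the orders at two percent turned are 0.37 in coupling partner and 0.71 in substrate, lower than the forecast's 0.6 and 1.1.

    substrate + coupling partner ⇌ intermediate (0.5658 M⁻¹ min⁻¹, 0.1524 min⁻¹)
    intermediate → target (0.5442 min⁻¹)
    substrate + coupling partner + target → 2 target (1.662 M⁻² min⁻¹)
    2 coupling partner ⇌ idle reagent dimer, settled at all times (56.00 M⁻¹)

While substrate and coupling partner were filling the intermediate, the spring run formed target at 0.010 M min⁻¹ at two percent turned. Later, with target standing, the step through target ran beside the step from the intermediate, and the spring run passed a quarter at 9.71 min and half at 19.4 min, where the chance per minute reckons 19.7 min. Carried to the dusk run from its 15 min reading, the same chance reckons 18.8 min for half, and the dusk run reached half at 18.7 min.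

All runs are simulated from invented constants, and the scatter is random.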